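## Retrosynthetic overview
1. The target comes from its bis-silyl ether by fluoride. The C8–C9 and C9–C10 bonds of the skipped enone come from one carbonylative Stille coupling (allylic chloride + CO + isobutenylstannane) on a prenyl end group activated by ene-type chlorination.
2. Key disconnection: the ArC(=O)CH2–C(CH3) array comes from a mirror-symmetric 1-aryl-3-homoprenyl-3-vinylcyclobutanol. A chiral rhodium catalyst cuts one of the two enantiotopic C1–CH2 ring bonds, the freed ring CH2 becomes the methyl group, and the quaternary centre appears as R.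
3. The cyclobutanol comes from the aryllithium of bis-silylated 4-bromoresorcinol and a 3,3-disubstituted cyclobutanone.
4. The cyclobutanone comes from myrcene and the two-carbon keteniminium ion of N,N-dimethylacetamide by [2+2] cycloaddition.
5. Rings: the arene is bought. The only ring built is the cyclobutane (step 2), and it is opened again in step 4.

The enantiomer of DTBM-SEGPHOS that gives the R ketone from 9 is chosen by trial. The two ligand antipodes are equally available, and the first ee and configuration check shows the sense of induction.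

## Route

Step 1
Reactants: 1 4-bromoresorcinol
Product: 2 1-bromo-2,4-bis(tert-butyldimethylsilyloxy)benzene
Conditions: TBSCl (2.3 equiv), imidazole, DMF, 23 °C
Reagents that add atoms: tert-butyldimethylsilyl chloride, CC(C)(C)[Si](C)(C)Cl
Why: Imidazole-promoted O-silylation caps both phenols so that the bromide can be lithiated, and silyl ethers are chosen because they can be removed at the end under buffered, near-neutral conditions that do not conjugate the skipped enone; no stereocentre is involved.

Step 2
Reactants: 3 β-myrcene (7-methyl-3-methyleneocta-1,6-diene); 4 N,N-dimethylacetamide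
Product: 7 3-(4-methylpent-3-en-1-yl)-3-vinylcyclobutan-1-one, via keteniminium triflate 5 (not isolated), via cyclobutaniminium triflate 6 (not isolated)
Conditions: Tf2O (1.2 equiv), 2,4,6-collidine (1.2 equiv), 3 (3 equiv), ClCH2CH2Cl, 0 to 80 °C; then H2O, 60 °C
Reagents that add atoms: water, O
Why: Ghosez keteniminium–alkene [2+2] cycloaddition, in which the electrophilic central carbon of 5 bonds to the unhindered =CH2 of the 1,1-disubstituted diene terminus (allyl-stabilised and less hindered than the trisubstituted alkene, with excess cheap 3 suppressing double addition), ring closure places both substituents on C3, and hydrolysis gives an achiral, mirror-symmetric ketone.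

Step 3
Reactants: 2 1-bromo-2,4-bis(tert-butyldimethylsilyloxy)benzene; 7 3-(4-methylpent-3-en-1-yl)-3-vinylcyclobutan-1-one
Product: 9 1-[2,4-bis(tert-butyldimethylsilyloxy)phenyl]-3-(4-methylpent-3-en-1-yl)-3-vinylcyclobutan-1-ol (aryl cis to vinyl), via aryllithium 8 (not isolated)
Conditions: n-BuLi (1.05 equiv), THF, −78 °C, 10 min; then 7, −78 °C; aq NH4Cl; chromatography
Reagents that add atoms: none
Why: Bromine–lithium exchange and 1,2-addition to the strained ketone (cold and short so that O-to-C silyl migration in 8 does not start); the carbinol carbon is only a relative stereo-element because the product keeps its mirror plane, attack past the flatter vinyl group is expected to win only about 2:1, and the isomer with aryl cis to vinyl is isolated pure because this relative configuration relays the catalyst's bond choice in step 4 to C3.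

Step 4
Reactants: 9 1-[2,4-bis(tert-butyldimethylsilyloxy)phenyl]-3-(4-methylpent-3-en-1-yl)-3-vinylcyclobutan-1-ol (aryl cis to vinyl)
Product: 10 (3R)-1-[2,4-bis(tert-butyldimethylsilyloxy)phenyl]-3,7-dimethyl-3-vinyloct-6-en-1-one
Conditions: [Rh(OH)(cod)]2 (2.5 mol %), DTBM-SEGPHOS (6 mol %) in the antipode that leads to the 3R ketone, t-BuOH (5 equiv), toluene, 100 °C
Reagents that add atoms: none
Why: Enantioselective rhodium-catalysed C–C activation of a prochiral tert-cyclobutanol by β-carbon elimination, in which the rhodium alkoxide in the chiral diphosphine pocket tells the two enantiotopic C1–CH2 bonds apart through the aryl/oxygen difference at C1, strain release drives the cleavage, and protodemetalation of the neopentyl-type carbon–rhodium bond (no β-hydrogen, t-BuOH as proton shuttle) turns that ring CH2 into the methyl group, creating the quaternary centre as R in an isomerisation that adds and loses no atoms.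

Step 5
Reactants: 10 (3R)-1-[2,4-bis(tert-butyldimethylsilyloxy)phenyl]-3,7-dimethyl-3-vinyloct-6-en-1-one
Product: 11 (3R)-1-[2,4-bis(tert-butyldimethylsilyloxy)phenyl]-6-chloro-3,7-dimethyl-3-vinyloct-7-en-1-one (C6 epimers)
Conditions: NCS (1.1 equiv), PhSeCl (10 mol %), MeCN, 23 °C
Reagents that add atoms: N-chlorosuccinimide, O=C1CCC(=O)N1Cl
Why: Selenium-catalysed ene-type allylic chlorination, in which the electrophilic selenium species engages only the electron-rich trisubstituted alkene (the neopentyl vinyl group, arene and ketone are far less nucleophilic) and oxidative elimination gives the transposed secondary allylic chloride; the C6 mixture is irrelevant because step 6 erases it, and C3 is untouched.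

Step 6
Reactants: 11 (3R)-1-[2,4-bis(tert-butyldimethylsilyloxy)phenyl]-6-chloro-3,7-dimethyl-3-vinyloct-7-en-1-one; 12 tributyl(2-methylprop-1-en-1-yl)stannane
Product: 13 (3R,6E)-1-[2,4-bis(tert-butyldimethylsilyloxy)phenyl]-3-ethenyl-3,7,11-trimethyldodeca-6,10-diene-1,9-dione
Conditions: Pd2(dba)3 (2.5 mol %), PPh3 (10 mol %), CO (3 atm), THF, 50 °C
Reagents that add atoms: carbon monoxide, [C-]#[O+]
Why: Carbonylative Stille coupling of an allylic chloride, in which oxidative addition to zerovalent palladium erases C6 in a 1-alkyl-2-methyl π-allyl unit that prefers the syn arrangement, CO inserts at the unsubstituted CH2 terminus, and isobutenyl transfer with reductive elimination gives the allyl vinyl ketone; the syn geometry becomes the 6E alkene (about 9:1 expected, Z isomer removed by chromatography), and the base-free medium keeps the β,γ-double bond out of conjugation.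

Step 7
Reactants: 13 (3R,6E)-1-[2,4-bis(tert-butyldimethylsilyloxy)phenyl]-3-ethenyl-3,7,11-trimethyldodeca-6,10-diene-1,9-dione
Product: 14 (3R,6E)-1-(2,4-dihydroxyphenyl)-3-ethenyl-3,7,11-trimethyldodeca-6,10-diene-1,9-dione (target)
Conditions: TBAF (2.2 equiv), AcOH (2.2 equiv), THF, 0 °C
Reagents that add atoms: none
Why: Fluoride cleavage of aryl silyl ethers, buffered with acetic acid so that no phenoxide or fluoride base can enolise the doubly activated C8 methylene and pull the 6E alkene into conjugation; the quaternary centre bears no acidic hydrogen and cannot epimerise.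

## Compound list
1 | 4-bromoresorcinol | Oc1ccc(Br)c(O)c1 | starting material
2 | 1-bromo-2,4-bis(tert-butyldimethylsilyloxy)benzene | CC(C)(C)[Si](C)(C)Oc1ccc(Br)c(O[Si](C)(C)C(C)(C)C)c1 | intermediate
3 | β-myrcene | C=CC(=C)CCC=C(C)C | starting material
4 | N,N-dimethylacetamide | CC(=O)N(C)C | starting material
5 | N,N-dimethylketeniminium triflate | C=C=[N+](C)C.[O-]S(=O)(=O)C(F)(F)F | intermediate
6 | N,N-dimethyl-3-(4-methylpent-3-en-1-yl)-3-vinylcyclobutan-1-iminium triflate | C[N+](C)=C1CC(C=C)(CCC=C(C)C)C1.[O-]S(=O)(=O)C(F)(F)F | intermediate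
7 | 3-(4-methylpent-3-en-1-yl)-3-vinylcyclobutan-1-one | O=C1CC(C=C)(CCC=C(C)C)C1 | intermediate
8 | 2,4-bis(tert-butyldimethylsilyloxy)phenyllithium | [Li]c1ccc(O[Si](C)(C)C(C)(C)C)cc1O[Si](C)(C)C(C)(C)C | intermediate
9 | 1-[2,4-bis(tert-butyldimethylsilyloxy)phenyl]-3-(4-methylpent-3-en-1-yl)-3-vinylcyclobutan-1-ol, aryl cis to vinyl (achiral) | O[C@]1(c2ccc(O[Si](C)(C)C(C)(C)C)cc2O[Si](C)(C)C(C)(C)C)C[C@](C=C)(CCC=C(C)C)C1 | intermediate
10 | (3R)-1-[2,4-bis(tert-butyldimethylsilyloxy)phenyl]-3,7-dimethyl-3-vinyloct-6-en-1-one | C=C[C@](C)(CCC=C(C)C)CC(=O)c1ccc(O[Si](C)(C)C(C)(C)C)cc1O[Si](C)(C)C(C)(C)C | intermediate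
11 | (3R)-1-[2,4-bis(tert-butyldimethylsilyloxy)phenyl]-6-chloro-3,7-dimethyl-3-vinyloct-7-en-1-one (C6 epimers) | C=C[C@](C)(CCC(Cl)C(C)=C)CC(=O)c1ccc(O[Si](C)(C)C(C)(C)C)cc1O[Si](C)(C)C(C)(C)C | intermediate
12 | tributyl(2-methylprop-1-en-1-yl)stannane | CC(C)=C[Sn](CCCC)(CCCC)CCCC | starting material
13 | (3R,6E)-1-[2,4-bis(tert-butyldimethylsilyloxy)phenyl]-3-ethenyl-3,7,11-trimethyldodeca-6,10-diene-1,9-dione | C=C[C@](C)(CC/C=C(\C)CC(=O)C=C(C)C)CC(=O)c1ccc(O[Si](C)(C)C(C)(C)C)cc1O[Si](C)(C)C(C)(C)C | intermediate
14 | (3R,6E)-1-(2,4-dihydroxyphenyl)-3-ethenyl-3,7,11-trimethyldodeca-6,10-diene-1,9-dione | C=C[C@](C)(CC/C=C(\C)CC(=O)C=C(C)C)CC(=O)c1ccc(O)cc1O | target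

## Step count and risks
Total step count: 7. Longest linear sequence: 6 (3 → 7 → 9 → 10 → 11 → 13 → 14; the arm from 1 is also 6).

**Step 4 is the most exposed.**
- The carbon–rhodium bond formed after ring cleavage sits two atoms from the vinyl group. Two side paths could outrun protonation: a 3-exo carbometalation with vinyl shift, or a 1,4-rhodium migration to the vinylic C–H followed by addition to the ketone, which would give a cyclopentenol.
- The level of induction with a bulky ortho-silyloxy aryl group is untested.
- The fallback sets the centre by auxiliary-controlled conjugate addition. It sets out from 2 and comes back at 10.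
- (E)-Geranic acid is activated with pivaloyl chloride and Et3N and joined to lithiated (S)-4-phenyloxazolidin-2-one. This gives (S)-3-[(2E)-3,7-dimethylocta-2,6-dienoyl]-4-phenyloxazolidin-2-one F1.
- Vinylmagnesium bromide with CuBr·SMe2 adds 1,4 to the chelated s-cis imide on the face away from the phenyl group. This gives (S)-3-[(3R)-3,7-dimethyl-3-vinyloct-6-enoyl]-4-phenyloxazolidin-2-one F2.
- MeNH(OMe)·HCl with AlMe3 converts it into (3R)-N-methoxy-N,3,7-trimethyl-3-vinyloct-6-enamide F3. Aryllithium 8, made from 2 as in step 3, then acylates F3 cleanly to 10.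

**Step 3 is second.**
- Vinyl and CH2R are of similar size, so the facial ratio may be close to 1:1.
- The catalyst reads the aryl/oxygen pair at C1, so the two epimers are expected to give opposite enantiomers with the same ligand. The ee of 10 therefore cannot exceed the isomeric purity of 9.
- The fallback drops any reliance on facial selectivity and makes the sequence stereoconvergent. It sets out from 7 (with 2) and comes back at 10.
- The co-formed epimer is 1-[2,4-bis(tert-butyldimethylsilyloxy)phenyl]-3-(4-methylpent-3-en-1-yl)-3-vinylcyclobutan-1-ol with hydroxyl cis to vinyl F4. It is collected from the same column, on silver-nitrate-doped silica if needed.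
- F4 is opened separately with [Rh(OH)(cod)]2 and DTBM-SEGPHOS of the required handedness, opposite to that chosen for 9. The mirror-image catalyst on the epimeric substrate cuts the bond that again delivers R, so all of the addition product ends up as 10.

**Step 6 is third.**
- The 6E geometry rests on the syn/anti preference of a 2-methyl-substituted π-allyl unit generated from a secondary chloride.
- Direct coupling without CO uptake or diene formation could also compete.
- The fallback fixes the geometry in the substrate before palladium is used. It sets out from 10 and comes back at 13.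
- SeO2 (0.3 equiv) with t-BuOOH in CH2Cl2 at 0 °C oxidises the E-methyl group through the ene and [2,3]-shift sequence. This gives (3R,6E)-1-[2,4-bis(tert-butyldimethylsilyloxy)phenyl]-8-hydroxy-3,7-dimethyl-3-vinyloct-6-en-1-one F5.
- MsCl, LiCl and 2,4,6-collidine in DMF at 0 °C give (3R,6E)-1-[2,4-bis(tert-butyldimethylsilyloxy)phenyl]-8-chloro-3,7-dimethyl-3-vinyloct-6-en-1-one F6.
- This primary E chloride enters the three-component coupling with CO and 12 directly as the syn π-allyl unit and keeps its geometry on the way to 13.

## Further compounds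
F1 | step 4 | (S)-3-[(2E)-3,7-dimethylocta-2,6-dienoyl]-4-phenyloxazolidin-2-one | CC(C)=CCC/C(C)=C/C(=O)N1[C@@H](c2ccccc2)COC1=O
F2 | step 4 | (S)-3-[(3R)-3,7-dimethyl-3-vinyloct-6-enoyl]-4-phenyloxazolidin-2-one | C=C[C@](C)(CCC=C(C)C)CC(=O)N1[C@@H](c2ccccc2)COC1=O
F3 | step 4 | (3R)-N-methoxy-N,3,7-trimethyl-3-vinyloct-6-enamide | C=C[C@](C)(CCC=C(C)C)CC(=O)N(C)OC
F4 | step 3 | 1-[2,4-bis(tert-butyldimethylsilyloxy)phenyl]-3-(4-methylpent-3-en-1-yl)-3-vinylcyclobutan-1-ol, hydroxyl cis to vinyl (achiral) | O[C@]1(c2ccc(O[Si](C)(C)C(C)(C)C)cc2O[Si](C)(C)C(C)(C)C)C[C@@](C=C)(CCC=C(C)C)C1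
F5 | step 6 | (3R,6E)-1-[2,4-bis(tert-butyldimethylsilyloxy)phenyl]-8-hydroxy-3,7-dimethyl-3-vinyloct-6-en-1-one | C=C[C@](C)(CC/C=C(\C)CO)CC(=O)c1ccc(O[Si](C)(C)C(C)(C)C)cc1O[Si](C)(C)C(C)(C)C
F6 | step 6 | (3R,6E)-1-[2,4-bis(tert-butyldimethylsilyloxy)phenyl]-8-chloro-3,7-dimethyl-3-vinyloct-6-en-1-one | C=C[C@](C)(CC/C=C(\C)CCl)CC(=O)c1ccc(O[Si](C)(C)C(C)(C)C)cc1O[Si](C)(C)C(C)(C)C
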